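**Retrosynthetic overview**

- Last bonds: the C19 laurate and the C11=C12 alkene, made by a Wittig reaction between a C25 ε-apocarotenyl ylide and a γ-hydroxy-enal masked as a lactol. C8 stays a carbinol until after the olefination.
- The lactol comes from a purchased butenolide ring, joined at C8–C9 to a β-ring acetaldehyde (Nozaki–Hiyama–Kishi). The butenolide ring fixes the C9=C10 geometry and tells C19 (alcohol) from C11 (aldehyde).
- β-Ring: C6 is sp2 in the target and is traced back to a ketone carbonyl. That makes C1 an enolisable isopropyl methine and C2 a primary halide next to the C3 oxygen. Because C3–O and C5 are 1,3-related across C4, a temporary γ-lactone (O on C3, an extra carboxyl carbon on C5) is built first from a β-keto ester and (R)-epichlorohydrin. The carbocycle is then closed C1–C2 onto it (bridged keto-lactone) and the extra carbon leaves as CO2.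
- ε-Ring: taken ready-made from ketoisophorone. C3' is set by asymmetric transfer hydrogenation, C6' by epoxidation, Wharton transposition and Wittig–Still rearrangement. The chain grows by Horner–Wadsworth–Emmons and Wittig steps with the C10 trienedial.
- Order of ring events: γ-lactone (step 1), β-carbocycle (step 4), lactone excision (step 5), ε-ring functionalised (steps 12–18), butenolide ring opened (steps 11 and 25).

Key step: step 4

Remark: carotenoid numbering is used for positions; the centre next to the ring ketone (C5, steps 5–7) and the C8 carbinol (steps 10–26) are carried as epimer mixtures because both become sp2 later, and the bromobutenolide, the C5 phosphonate and the C10 dialdehyde are taken as purchasable.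

**Route**

Step 1
Reactants: 1 ethyl 4-methyl-3-oxopentanoate; 2 (2R)-2-(chloromethyl)oxirane [(R)-epichlorohydrin]
Product: 3 (5R)-5-(chloromethyl)-3-(2-methylpropanoyl)oxolan-2-one (C3 epimers)
Conditions: NaOEt (1 equiv), EtOH, 45 °C; then AcOH
Reagents that add atoms: none
Why: C-alkylation of the β-keto ester sodium enolate at the unsubstituted epoxide carbon of 2 followed by lactonisation of the alkoxide onto the ester (the classical β-keto ester plus epichlorohydrin route to α-acyl-δ-chloro-γ-valerolactones) should give 3; the C–O bond of the stereocentre is never broken, so the (R) centre of 2 becomes C3 of the carotenoid unchanged.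

Step 2
Reactants: 3 (5R)-5-(chloromethyl)-3-(2-methylpropanoyl)oxolan-2-one
Product: 4 (3S,5R)-5-(chloromethyl)-3-methyl-3-(2-methylpropanoyl)oxolan-2-one (acyl group cis to CH2Cl)
Conditions: K2CO3, MeI, acetone, 25 → 50 °C
Reagents that add atoms: iodomethane (CI)
Why: C-methylation of the β-dicarbonyl enolate, in which iodomethane should attack the planar enolate from the ring face opposite the chloromethyl group, so that the new quaternary centre carries its acyl group cis to CH2Cl (the minor epimer cannot cyclise later and is removed by chromatography here).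

Step 3
Reactants: 4 (3S,5R)-5-(chloromethyl)-3-methyl-3-(2-methylpropanoyl)oxolan-2-one
Product: 5 (3S,5R)-5-(iodomethyl)-3-methyl-3-(2-methylpropanoyl)oxolan-2-one
Conditions: NaI, butanone, 80 °C
Reagents that add atoms: sodium iodide ([Na+].[I-])
Why: Finkelstein halide exchange by SN2 at the primary carbon, driven by precipitation of NaCl, installs the softer leaving group for C-alkylation; no stereocentre is involved.

Step 4
Reactants: 5 (3S,5R)-5-(iodomethyl)-3-methyl-3-(2-methylpropanoyl)oxolan-2-one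
Product: 6 (1S,5S)-1,3,3-trimethyl-6-oxabicyclo[3.2.1]octane-2,7-dione
Conditions: KN(SiMe3)2 (1.05 equiv), THF, −78 → 0 °C
Reagents that add atoms: none
Why: KN(SiMe3)2 removes the only acidic hydrogen, the isopropyl methine at C1 (C5 is quaternary and the lactone has no α-hydrogen), and the potassium enolate displaces iodide from the primary carbon C2 in an intramolecular SN2 reaction. The closest known reaction type is the intramolecular C-alkylation of ketone enolates by ω-haloalkyl chains, which is used routinely to build bridged bicyclic ketones. The six-membered carbocycle closes in a 6-(enolendo)-exo-tet mode, and because the lactone already spans C3 and C5 the product is a 6-oxabicyclo[3.2.1]octane. No new stereocentre is formed (C1 carries two methyl groups): C3 comes unchanged from 2, and C5, set in step 2, only has to hold the acyl group cis to the iodomethyl arm. The step needs C- instead of O-alkylation and a single enolate; the soft iodide, the potassium enolate in THF and the cis-1,3 hold of the lactone on the two arms should secure the first, and the blocked C5 secures the second. In one operation it delivers the ring, the quaternary C1 and a C6 carbonyl that, once the lactone carbon is lost, has its only neighbouring hydrogen on C5, which later fixes the position of the ring double bond.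

Step 5
Reactants: 6 (1S,5S)-1,3,3-trimethyl-6-oxabicyclo[3.2.1]octane-2,7-dione
Product: 8 (4R)-4-hydroxy-2,2,6-trimethylcyclohexan-1-one (C6 epimers), via keto acid 7 (not isolated)
Conditions: LiOH, THF–H2O, 25 °C; then HCl (pH 3), 60 °C
Reagents that add atoms: none
Why: Saponification of the bridged lactone followed by thermal decarboxylation of the β-keto acid (possible only after ring opening, when the enol is no longer at a bridgehead) removes the temporary carboxyl carbon; the C3–O bond is untouched and the centre next to the ketone forms as an epimer mixture that is erased in step 8.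

Step 6
Reactants: 8 (4R)-4-hydroxy-2,2,6-trimethylcyclohexan-1-one
Product: 9 (4R)-4-[(tert-butyldimethylsilyl)oxy]-2,2,6-trimethylcyclohexan-1-one (C6 epimers)
Conditions: t-BuMe2SiCl, imidazole, DMF, 25 °C
Reagents that add atoms: tert-butyldimethylsilyl chloride (CC(C)(C)[Si](C)(C)Cl)
Why: Standard silylation of the secondary alcohol (imidazole-catalysed silyl transfer) protects C3–OH against the ylide, the aluminium Lewis acid and the hydride reagents to come.

Step 7
Reactants: 9 (4R)-4-[(tert-butyldimethylsilyl)oxy]-2,2,6-trimethylcyclohexan-1-one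
Product: 10 tert-butyldimethyl{[(1R)-3,3,5-trimethyl-4-methylidenecyclohexyl]oxy}silane (C5 epimers)
Conditions: Ph3PCH3Br, KOt-Bu, toluene, 90 °C
Reagents that add atoms: methyltriphenylphosphonium bromide ([Br-].C[P+](c1ccccc1)(c1ccccc1)c1ccccc1)
Why: Wittig methylenation with an excess of the unstabilised ylide at elevated temperature, conditions under which hindered 2,2,6-trisubstituted cyclohexanones are known to react, introduces C7; epimerisation next to the carbonyl is of no consequence.

Step 8
Reactants: 10 tert-butyldimethyl{[(1R)-3,3,5-trimethyl-4-methylidenecyclohexyl]oxy}silane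
Product: 11 2-{(4R)-4-[(tert-butyldimethylsilyl)oxy]-2,6,6-trimethylcyclohex-1-en-1-yl}ethan-1-ol
Conditions: (CH2O)n, Me2AlCl, CH2Cl2, 0 → 25 °C
Reagents that add atoms: formaldehyde, used as paraformaldehyde (C=O)
Why: Lewis-acid-promoted carbonyl-ene reaction of the 1,1-disubstituted alkene with formaldehyde: the only allylic hydrogen is at C5, so both epimers of 10 should converge on the tetrasubstituted C5=C6 alkene while C8 is attached to C7, and no stereocentre is created.

Step 9
Reactants: 11 2-{(4R)-4-[(tert-butyldimethylsilyl)oxy]-2,6,6-trimethylcyclohex-1-en-1-yl}ethan-1-ol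
Product: 12 {(4R)-4-[(tert-butyldimethylsilyl)oxy]-2,6,6-trimethylcyclohex-1-en-1-yl}acetaldehyde
Conditions: Dess–Martin periodinane, pyridine, CH2Cl2, 0 °C
Reagents that add atoms: none
Why: Dess–Martin oxidation of the primary alcohol under buffered, non-basic conditions should give the β,γ-unsaturated aldehyde without moving the tetrasubstituted double bond.

Step 10
Reactants: 12 {(4R)-4-[(tert-butyldimethylsilyl)oxy]-2,6,6-trimethylcyclohex-1-en-1-yl}acetaldehyde; 13 4-bromofuran-2(5H)-one
Product: 14 4-(2-{(4R)-4-[(tert-butyldimethylsilyl)oxy]-2,6,6-trimethylcyclohex-1-en-1-yl}-1-hydroxyethyl)furan-2(5H)-one (carbinol epimers)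
Conditions: CrCl2 (4 equiv), NiCl2 (2 mol %), DMF–THF, 25 °C
Reagents that add atoms: none
Why: Nozaki–Hiyama–Kishi coupling (zerovalent nickel inserts into the activated vinyl bromide, the vinyl group passes to trivalent chromium and adds to the aldehyde) tolerates the lactone and the enolisable aldehyde; the C8 carbinol is formed without control, which is harmless because C8 is oxidised in step 27.

Step 11
Reactants: 14 4-(2-{(4R)-4-[(tert-butyldimethylsilyl)oxy]-2,6,6-trimethylcyclohex-1-en-1-yl}-1-hydroxyethyl)furan-2(5H)-one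
Product: 15 4-(2-{(4R)-4-[(tert-butyldimethylsilyl)oxy]-2,6,6-trimethylcyclohex-1-en-1-yl}-1-hydroxyethyl)-2,5-dihydrofuran-2-ol (epimer mixture)
Conditions: i-Bu2AlH (3 equiv), CH2Cl2, −78 °C; aq. potassium sodium tartrate
Reagents that add atoms: none
Why: Low-temperature i-Bu2AlH reduction stops at the lactol stage of the α,β-unsaturated lactone (one equivalent is used up by the free hydroxyl), and the five-membered ring keeps C19–O and C11 cis on the C9=C10 bond.

Step 12
Reactants: 16 2,6,6-trimethylcyclohex-2-ene-1,4-dione (ketoisophorone)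
Product: 17 (4R)-4-hydroxy-2,6,6-trimethylcyclohex-2-en-1-one
Conditions: RuCl(p-cymene)[(R,R)-TsDPEN] (0.5 mol %), HCO2H–Et3N (5:2), CH2Cl2, 25 °C
Reagents that add atoms: none
Why: Noyori-type asymmetric transfer hydrogenation: the catalyst should reduce only the unhindered C4 carbonyl (the other is flanked by a quaternary carbon and a methyl-bearing vinylic carbon), and the (R,R)-ligand should direct hydride to the face that gives the (R)-alcohol, the future C3'.

Step 13
Reactants: 17 (4R)-4-hydroxy-2,6,6-trimethylcyclohex-2-en-1-one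
Product: 18 (4R)-2,6,6-trimethyl-4-[(triisopropylsilyl)oxy]cyclohex-2-en-1-one
Conditions: i-Pr3SiOTf, 2,6-lutidine, CH2Cl2, 0 °C
Reagents that add atoms: triisopropylsilyl trifluoromethanesulfonate (CC(C)[Si](OS(=O)(=O)C(F)(F)F)(C(C)C)C(C)C)
Why: Silylation with the triflate and a hindered pyridine base; the triisopropylsilyl group is chosen because it should not migrate to the neighbouring alkoxide in step 16.

Step 14
Reactants: 18 (4R)-2,6,6-trimethyl-4-[(triisopropylsilyl)oxy]cyclohex-2-en-1-one
Product: 19 (1S,5R,6S)-1,3,3-trimethyl-5-[(triisopropylsilyl)oxy]-7-oxabicyclo[4.1.0]heptan-2-one (epoxide trans to the silyloxy group)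
Conditions: H2O2 (30% aq), NaOH (0.3 equiv), MeOH, 0 °C
Reagents that add atoms: hydrogen peroxide (OO)
Why: Weitz–Scheffer nucleophilic epoxidation, in which hydroperoxide adds to the β-carbon anti to the adjacent silyloxy group and the enolate closes the ring, so that the epoxide should form trans to the C3' oxygen.

Step 15
Reactants: 19 (1S,5R,6S)-1,3,3-trimethyl-5-[(triisopropylsilyl)oxy]-7-oxabicyclo[4.1.0]heptan-2-one
Product: 21 (1R,6R)-2,4,4-trimethyl-6-[(triisopropylsilyl)oxy]cyclohex-2-en-1-ol, via epoxy hydrazone 20 (not isolated)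
Conditions: N2H4·H2O, AcOH (cat.), MeOH, 0 → 25 °C
Reagents that add atoms: none
Why: Wharton transposition: the hydrazone of the epoxy ketone fragments with loss of N2 to the transposed allylic alcohol, and because the C4'–O bond of the epoxide is kept, the new hydroxyl is trans to the C3' silyloxy group.

Step 16
Reactants: 21 (1R,6R)-2,4,4-trimethyl-6-[(triisopropylsilyl)oxy]cyclohex-2-en-1-ol
Product: 22 tributyl[({(1R,6R)-2,4,4-trimethyl-6-[(triisopropylsilyl)oxy]cyclohex-2-en-1-yl}oxy)methyl]stannane
Conditions: KH, Bu3SnCH2I, THF, 0 → 25 °C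
Reagents that add atoms: tributyl(iodomethyl)stannane (CCCC[Sn](CI)(CCCC)CCCC)
Why: Williamson etherification of the potassium alkoxide with the reactive α-stannyl iodide gives the precursor of the rearrangement without touching a stereocentre.

Step 17
Reactants: 22 tributyl[({(1R,6R)-2,4,4-trimethyl-6-[(triisopropylsilyl)oxy]cyclohex-2-en-1-yl}oxy)methyl]stannane
Product: 23 {(1R,4R)-2,6,6-trimethyl-4-[(triisopropylsilyl)oxy]cyclohex-2-en-1-yl}methanol
Conditions: n-BuLi, THF, −78 → −40 °C
Reagents that add atoms: none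
Why: Wittig–Still [2,3]-sigmatropic rearrangement: tin–lithium exchange gives the α-alkoxymethyllithium, which is transferred suprafacially from the C4' oxygen to C6', so that C7' is installed on the face the oxygen occupied (trans to the C3' oxygen) and the double bond moves to C4'=C5'.

Step 18
Reactants: 23 {(1R,4R)-2,6,6-trimethyl-4-[(triisopropylsilyl)oxy]cyclohex-2-en-1-yl}methanol
Product: 24 (1R,4R)-2,6,6-trimethyl-4-[(triisopropylsilyl)oxy]cyclohex-2-ene-1-carbaldehyde
Conditions: Dess–Martin periodinane, pyridine, CH2Cl2, 0 °C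
Reagents that add atoms: none
Why: Dess–Martin oxidation under buffered conditions should give the aldehyde without epimerising the α-centre (C6') or conjugating the β,γ-double bond, provided the product is used at once.

Step 19
Reactants: 24 (1R,4R)-2,6,6-trimethyl-4-[(triisopropylsilyl)oxy]cyclohex-2-ene-1-carbaldehyde; 25 ethyl (2E)-4-(diethoxyphosphoryl)-3-methylbut-2-enoate
Product: 26 ethyl (2E,4E)-3-methyl-5-{(1R,4R)-2,6,6-trimethyl-4-[(triisopropylsilyl)oxy]cyclohex-2-en-1-yl}penta-2,4-dienoate
Conditions: 25, LiN(SiMe3)2, THF, −78 °C; then 24, −78 → 0 °C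
Reagents that add atoms: none
Why: Horner–Wadsworth–Emmons olefination with the vinylogous phosphonate anion, a weak base that should not enolise the aldehyde, forms C7'=C8' with E geometry and brings in C9'=C10' mainly as the E isomer (any 9'Z material is removed by chromatography).

Step 20
Reactants: 26 ethyl (2E,4E)-3-methyl-5-{(1R,4R)-2,6,6-trimethyl-4-[(triisopropylsilyl)oxy]cyclohex-2-en-1-yl}penta-2,4-dienoate
Product: 27 (2E,4E)-3-methyl-5-{(1R,4R)-2,6,6-trimethyl-4-[(triisopropylsilyl)oxy]cyclohex-2-en-1-yl}penta-2,4-dien-1-ol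
Conditions: i-Bu2AlH, CH2Cl2, −78 °C; aq. potassium sodium tartrate
Reagents that add atoms: none
Why: i-Bu2AlH reduction of the dienoate to the allylic alcohol (1,2-reduction of an ester) leaves the silyl ether and the stereocentres untouched.

Step 21
Reactants: 27 (2E,4E)-3-methyl-5-{(1R,4R)-2,6,6-trimethyl-4-[(triisopropylsilyl)oxy]cyclohex-2-en-1-yl}penta-2,4-dien-1-ol
Product: 29 [(2E,4E)-3-methyl-5-{(1R,4R)-2,6,6-trimethyl-4-[(triisopropylsilyl)oxy]cyclohex-2-en-1-yl}penta-2,4-dien-1-yl]triphenylphosphonium bromide, via allylic bromide 28 (not isolated)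
Conditions: CBr4, PPh3, CH2Cl2, −20 °C; then PPh3, 25 °C
Reagents that add atoms: triphenylphosphine (c1ccccc1P(c1ccccc1)c1ccccc1); carbon tetrabromide (BrC(Br)(Br)Br)
Why: Appel bromination under neutral conditions followed by SN2 quaternisation of triphenylphosphine at the primary allylic carbon gives the Wittig salt without exposing the allylic silyl ether to acid.

Step 22
Reactants: 29 [(2E,4E)-3-methyl-5-{(1R,4R)-2,6,6-trimethyl-4-[(triisopropylsilyl)oxy]cyclohex-2-en-1-yl}penta-2,4-dien-1-yl]triphenylphosphonium bromide; 30 (2E,4E,6E)-2,7-dimethylocta-2,4,6-trienedial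
Product: 32 (3R,6R)-3-[(triisopropylsilyl)oxy]-12'-apo-ε-caroten-12'-al, via ylide 31 (not isolated)
Conditions: NaOMe, MeOH–CH2Cl2, 0 → 25 °C, 30 in excess (2.5 equiv); then EtOAc, 70 °C
Reagents that add atoms: none
Why: Wittig olefination of the semi-stabilised ylide with an excess of the symmetrical dialdehyde should give mono-condensation at one formyl group; the new C11'=C12' bond forms as an E/Z mixture and the hindered Z isomer isomerises thermally to E.

Step 23
Reactants: 32 (3R,6R)-3-[(triisopropylsilyl)oxy]-12'-apo-ε-caroten-12'-al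
Product: 33 (3R,6R)-3-[(triisopropylsilyl)oxy]-12'-apo-ε-caroten-12'-ol
Conditions: NaBH4, MeOH–THF, 0 °C
Reagents that add atoms: none
Why: NaBH4 reduces the conjugated aldehyde to the primary allylic alcohol by 1,2-hydride addition without affecting the polyene.

Step 24
Reactants: 33 (3R,6R)-3-[(triisopropylsilyl)oxy]-12'-apo-ε-caroten-12'-ol
Product: 35 {(3R,6R)-3-[(triisopropylsilyl)oxy]-12'-apo-ε-caroten-12'-yl}triphenylphosphonium bromide, via allylic bromide 34 (not isolated)
Conditions: CBr4, PPh3, CH2Cl2, −30 °C; then PPh3, 0 → 25 °C, dark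
Reagents that add atoms: triphenylphosphine (c1ccccc1P(c1ccccc1)c1ccccc1); carbon tetrabromide (BrC(Br)(Br)Br)
Why: Appel bromination and in-situ quaternisation of triphenylphosphine, as in step 21, convert the polyenyl alcohol into the C25 Wittig salt under non-acidic conditions at low temperature.

Step 25
Reactants: 35 {(3R,6R)-3-[(triisopropylsilyl)oxy]-12'-apo-ε-caroten-12'-yl}triphenylphosphonium bromide; 15 4-(2-{(4R)-4-[(tert-butyldimethylsilyl)oxy]-2,6,6-trimethylcyclohex-1-en-1-yl}-1-hydroxyethyl)-2,5-dihydrofuran-2-ol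
Product: 37 (3R,3'R,6'R)-3-[(tert-butyldimethylsilyl)oxy]-3'-[(triisopropylsilyl)oxy]-7,8-dihydro-β,ε-carotene-8,19-diol (C8 epimers), via ylide 36 (not isolated)
Conditions: NaOMe, MeOH–CH2Cl2, 0 → 25 °C; then EtOAc, 70 °C, dark
Reagents that add atoms: none
Why: Wittig olefination of the open hydroxy-enal form of the lactol with the polyenyl ylide (free hydroxyls are tolerated under methoxide conditions) forms C11=C12, the Z isomer being isomerised thermally, while the C9=C10 geometry is inherited from the butenolide ring.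

Step 26
Reactants: 37 (3R,3'R,6'R)-3-[(tert-butyldimethylsilyl)oxy]-3'-[(triisopropylsilyl)oxy]-7,8-dihydro-β,ε-carotene-8,19-diol; 38 dodecanoyl chloride
Product: 39 (3R,3'R,6'R)-3-[(tert-butyldimethylsilyl)oxy]-8-hydroxy-3'-[(triisopropylsilyl)oxy]-7,8-dihydro-β,ε-caroten-19-yl dodecanoate
Conditions: 38 (1.05 equiv), 2,4,6-collidine, CH2Cl2, −40 °C
Reagents that add atoms: none
Why: Acylation with one equivalent of acid chloride at low temperature (nucleophilic acyl substitution) should select the primary allylic C19 hydroxyl over the hindered secondary C8 hydroxyl.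

Step 27
Reactants: 39 (3R,3'R,6'R)-3-[(tert-butyldimethylsilyl)oxy]-8-hydroxy-3'-[(triisopropylsilyl)oxy]-7,8-dihydro-β,ε-caroten-19-yl dodecanoate
Product: 40 (3R,3'R,6'R)-3-[(tert-butyldimethylsilyl)oxy]-8-oxo-3'-[(triisopropylsilyl)oxy]-7,8-dihydro-β,ε-caroten-19-yl dodecanoate
Conditions: MnO2 (activated, excess), CH2Cl2, 25 °C, dark
Reagents that add atoms: none
Why: MnO2 oxidation is specific for allylic alcohols, so the C8 carbinol next to the polyene should be oxidised to the conjugated ketone while the ester, the silyl ethers and the doubly activated C7 methylene are left alone.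

Step 28
Reactants: 40 (3R,3'R,6'R)-3-[(tert-butyldimethylsilyl)oxy]-8-oxo-3'-[(triisopropylsilyl)oxy]-7,8-dihydro-β,ε-caroten-19-yl dodecanoate
Product: 41 (3R,3'R,6'R)-3,3'-dihydroxy-8-oxo-7,8-dihydro-β,ε-caroten-19-yl dodecanoate (CNP0415583.1)
Conditions: HF·pyridine, pyridine, THF, 0 → 25 °C
Reagents that add atoms: none
Why: Fluoride-mediated desilylation with pyridine-buffered HF removes both silyl ethers without cleaving the laurate, enolising the β,γ-unsaturated ketone or ionising the allylic C3' alcohol.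

**Compound list**

1 | ethyl 4-methyl-3-oxopentanoate | CCOC(=O)CC(=O)C(C)C | starting material
2 | (2R)-2-(chloromethyl)oxirane | ClC[C@H]1CO1 | starting material
3 | (5R)-5-(chloromethyl)-3-(2-methylpropanoyl)oxolan-2-one (C3 epimers) | ClC[C@H]1CC(C(=O)C(C)C)C(=O)O1 | intermediate
4 | (3S,5R)-5-(chloromethyl)-3-methyl-3-(2-methylpropanoyl)oxolan-2-one | ClC[C@H]1C[C@@](C)(C(=O)C(C)C)C(=O)O1 | intermediate
5 | (3S,5R)-5-(iodomethyl)-3-methyl-3-(2-methylpropanoyl)oxolan-2-one | IC[C@H]1C[C@@](C)(C(=O)C(C)C)C(=O)O1 | intermediate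
6 | (1S,5S)-1,3,3-trimethyl-6-oxabicyclo[3.2.1]octane-2,7-dione | C1[C@H]2C[C@@](C)(C(=O)C1(C)C)C(=O)O2 | intermediate
7 | (1S,5S)-5-hydroxy-1,3,3-trimethyl-2-oxocyclohexane-1-carboxylic acid (not isolated) | C1[C@H](O)C[C@@](C)(C(=O)C1(C)C)C(=O)O | intermediate
8 | (4R)-4-hydroxy-2,2,6-trimethylcyclohexan-1-one (C6 epimers) | CC1C[C@@H](O)CC(C)(C)C1=O | intermediate
9 | (4R)-4-[(tert-butyldimethylsilyl)oxy]-2,2,6-trimethylcyclohexan-1-one (C6 epimers) | CC1C[C@@H](O[Si](C)(C)C(C)(C)C)CC(C)(C)C1=O | intermediate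
10 | tert-butyldimethyl{[(1R)-3,3,5-trimethyl-4-methylidenecyclohexyl]oxy}silane (C5 epimers) | CC1C[C@@H](O[Si](C)(C)C(C)(C)C)CC(C)(C)C1=C | intermediate
11 | 2-{(4R)-4-[(tert-butyldimethylsilyl)oxy]-2,6,6-trimethylcyclohex-1-en-1-yl}ethan-1-ol | OCCC1=C(C)C[C@@H](O[Si](C)(C)C(C)(C)C)CC1(C)C | intermediate
12 | {(4R)-4-[(tert-butyldimethylsilyl)oxy]-2,6,6-trimethylcyclohex-1-en-1-yl}acetaldehyde | O=CCC1=C(C)C[C@@H](O[Si](C)(C)C(C)(C)C)CC1(C)C | intermediate
13 | 4-bromofuran-2(5H)-one | O=C1OCC(Br)=C1 | starting material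
14 | 4-(2-{(4R)-4-[(tert-butyldimethylsilyl)oxy]-2,6,6-trimethylcyclohex-1-en-1-yl}-1-hydroxyethyl)furan-2(5H)-one (carbinol epimers) | O=C1OCC(C(O)CC2=C(C)C[C@@H](O[Si](C)(C)C(C)(C)C)CC2(C)C)=C1 | intermediate
15 | 4-(2-{(4R)-4-[(tert-butyldimethylsilyl)oxy]-2,6,6-trimethylcyclohex-1-en-1-yl}-1-hydroxyethyl)-2,5-dihydrofuran-2-ol (epimer mixture) | OC1OCC(C(O)CC2=C(C)C[C@@H](O[Si](C)(C)C(C)(C)C)CC2(C)C)=C1 | intermediate
16 | 2,6,6-trimethylcyclohex-2-ene-1,4-dione | CC1=CC(=O)CC(C)(C)C1=O | starting material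
17 | (4R)-4-hydroxy-2,6,6-trimethylcyclohex-2-en-1-one | CC1=C[C@H](O)CC(C)(C)C1=O | intermediate
18 | (4R)-2,6,6-trimethyl-4-[(triisopropylsilyl)oxy]cyclohex-2-en-1-one | CC1=C[C@H](O[Si](C(C)C)(C(C)C)C(C)C)CC(C)(C)C1=O | intermediate
19 | (1S,5R,6S)-1,3,3-trimethyl-5-[(triisopropylsilyl)oxy]-7-oxabicyclo[4.1.0]heptan-2-one | C[C@]12O[C@H]1[C@H](O[Si](C(C)C)(C(C)C)C(C)C)CC(C)(C)C2=O | intermediate
20 | hydrazone of 19 at the ring carbonyl (not isolated) | C[C@]12O[C@H]1[C@H](O[Si](C(C)C)(C(C)C)C(C)C)CC(C)(C)C2=NN | intermediate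
21 | (1R,6R)-2,4,4-trimethyl-6-[(triisopropylsilyl)oxy]cyclohex-2-en-1-ol (trans) | CC1=CC(C)(C)C[C@@H](O[Si](C(C)C)(C(C)C)C(C)C)[C@@H]1O | intermediate
22 | tributyl[({(1R,6R)-2,4,4-trimethyl-6-[(triisopropylsilyl)oxy]cyclohex-2-en-1-yl}oxy)methyl]stannane | CC1=CC(C)(C)C[C@@H](O[Si](C(C)C)(C(C)C)C(C)C)[C@@H]1OC[Sn](CCCC)(CCCC)CCCC | intermediate
23 | {(1R,4R)-2,6,6-trimethyl-4-[(triisopropylsilyl)oxy]cyclohex-2-en-1-yl}methanol | OC[C@H]1C(C)=C[C@H](O[Si](C(C)C)(C(C)C)C(C)C)CC1(C)C | intermediate
24 | (1R,4R)-2,6,6-trimethyl-4-[(triisopropylsilyl)oxy]cyclohex-2-ene-1-carbaldehyde | O=C[C@H]1C(C)=C[C@H](O[Si](C(C)C)(C(C)C)C(C)C)CC1(C)C | intermediate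
25 | ethyl (2E)-4-(diethoxyphosphoryl)-3-methylbut-2-enoate | CCOC(=O)/C=C(\C)CP(=O)(OCC)OCC | starting material
26 | ethyl (2E,4E)-3-methyl-5-{(1R,4R)-2,6,6-trimethyl-4-[(triisopropylsilyl)oxy]cyclohex-2-en-1-yl}penta-2,4-dienoate | CCOC(=O)/C=C(C)/C=C/[C@H]1C(C)=C[C@H](O[Si](C(C)C)(C(C)C)C(C)C)CC1(C)C | intermediate
27 | (2E,4E)-3-methyl-5-{(1R,4R)-2,6,6-trimethyl-4-[(triisopropylsilyl)oxy]cyclohex-2-en-1-yl}penta-2,4-dien-1-ol | OC/C=C(C)/C=C/[C@H]1C(C)=C[C@H](O[Si](C(C)C)(C(C)C)C(C)C)CC1(C)C | intermediate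
28 | primary allylic bromide of 27, OH replaced by Br (not isolated) | BrC/C=C(C)/C=C/[C@H]1C(C)=C[C@H](O[Si](C(C)C)(C(C)C)C(C)C)CC1(C)C | intermediate
29 | [(2E,4E)-3-methyl-5-{(1R,4R)-2,6,6-trimethyl-4-[(triisopropylsilyl)oxy]cyclohex-2-en-1-yl}penta-2,4-dien-1-yl]triphenylphosphonium bromide | [Br-].c1ccccc1[P+](c1ccccc1)(c1ccccc1)C/C=C(C)/C=C/[C@H]1C(C)=C[C@H](O[Si](C(C)C)(C(C)C)C(C)C)CC1(C)C | intermediate
30 | (2E,4E,6E)-2,7-dimethylocta-2,4,6-trienedial | O=C/C(C)=C/C=C/C=C(C)/C=O | starting material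
31 | phosphorus ylide of 29 (not isolated) | c1ccccc1P(c1ccccc1)(c1ccccc1)=C/C=C(C)/C=C/[C@H]1C(C)=C[C@H](O[Si](C(C)C)(C(C)C)C(C)C)CC1(C)C | intermediate
32 | (3R,6R)-3-[(triisopropylsilyl)oxy]-12'-apo-ε-caroten-12'-al | O=C/C(C)=C/C=C/C=C(C)/C=C/C=C(C)/C=C/[C@H]1C(C)=C[C@H](O[Si](C(C)C)(C(C)C)C(C)C)CC1(C)C | intermediate
33 | (3R,6R)-3-[(triisopropylsilyl)oxy]-12'-apo-ε-caroten-12'-ol | OC/C(C)=C/C=C/C=C(C)/C=C/C=C(C)/C=C/[C@H]1C(C)=C[C@H](O[Si](C(C)C)(C(C)C)C(C)C)CC1(C)C | intermediate
34 | primary allylic bromide of 33, OH replaced by Br (not isolated) | BrC/C(C)=C/C=C/C=C(C)/C=C/C=C(C)/C=C/[C@H]1C(C)=C[C@H](O[Si](C(C)C)(C(C)C)C(C)C)CC1(C)C | intermediate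
35 | {(3R,6R)-3-[(triisopropylsilyl)oxy]-12'-apo-ε-caroten-12'-yl}triphenylphosphonium bromide | [Br-].c1ccccc1[P+](c1ccccc1)(c1ccccc1)C/C(C)=C/C=C/C=C(C)/C=C/C=C(C)/C=C/[C@H]1C(C)=C[C@H](O[Si](C(C)C)(C(C)C)C(C)C)CC1(C)C | intermediate
36 | phosphorus ylide of 35 (not isolated) | c1ccccc1P(c1ccccc1)(c1ccccc1)=C/C(C)=C/C=C/C=C(C)/C=C/C=C(C)/C=C/[C@H]1C(C)=C[C@H](O[Si](C(C)C)(C(C)C)C(C)C)CC1(C)C | intermediate
37 | (3R,3'R,6'R)-3-[(tert-butyldimethylsilyl)oxy]-3'-[(triisopropylsilyl)oxy]-7,8-dihydro-β,ε-carotene-8,19-diol (C8 epimers) | OC\C(=C/C=C/C(C)=C/C=C/C=C(C)/C=C/C=C(C)/C=C/[C@H]1C(C)=C[C@H](O[Si](C(C)C)(C(C)C)C(C)C)CC1(C)C)C(O)CC1=C(C)C[C@@H](O[Si](C)(C)C(C)(C)C)CC1(C)C | intermediate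
38 | dodecanoyl chloride | CCCCCCCCCCCC(=O)Cl | starting material
39 | (3R,3'R,6'R)-3-[(tert-butyldimethylsilyl)oxy]-8-hydroxy-3'-[(triisopropylsilyl)oxy]-7,8-dihydro-β,ε-caroten-19-yl dodecanoate (C8 epimers) | CCCCCCCCCCCC(=O)OC\C(=C/C=C/C(C)=C/C=C/C=C(C)/C=C/C=C(C)/C=C/[C@H]1C(C)=C[C@H](O[Si](C(C)C)(C(C)C)C(C)C)CC1(C)C)C(O)CC1=C(C)C[C@@H](O[Si](C)(C)C(C)(C)C)CC1(C)C | intermediate
40 | (3R,3'R,6'R)-3-[(tert-butyldimethylsilyl)oxy]-8-oxo-3'-[(triisopropylsilyl)oxy]-7,8-dihydro-β,ε-caroten-19-yl dodecanoate | CCCCCCCCCCCC(=O)OC\C(=C/C=C/C(C)=C/C=C/C=C(C)/C=C/C=C(C)/C=C/[C@H]1C(C)=C[C@H](O[Si](C(C)C)(C(C)C)C(C)C)CC1(C)C)C(=O)CC1=C(C)C[C@@H](O[Si](C)(C)C(C)(C)C)CC1(C)C | intermediate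
41 | (3R,3'R,6'R)-3,3'-dihydroxy-8-oxo-7,8-dihydro-β,ε-caroten-19-yl dodecanoate (CNP0415583.1) | CCCCCCCCCCCC(=O)OC\C(=C/C=C/C(C)=C/C=C/C=C(C)/C=C/C=C(C)/C=C/[C@H]1C(C)=C[C@H](O)CC1(C)C)C(=O)CC1=C(C)C[C@@H](O)CC1(C)C | target

**Step count and risks**

Total step count: 28 (steps 1–11 β-ring branch, steps 12–24 ε-ring and polyene branch, steps 25–28 union and end game).
Longest linear sequence: 17 steps (steps 12–28, from 16).

Steps most likely to fail:

1. Step 4 (ring closure). The enolate may alkylate on oxygen instead of carbon, giving a bridged enol ether, or close slowly because the nucleophilic carbon is fully substituted. Poor facial selectivity in step 2 would also show up here as material that cannot cyclise. The fallback drops the lactone template. It sets out from 4, which is hydrolysed and decarboxylated in hot aqueous HCl–AcOH to the open chlorohydrin ketone (6R)-7-chloro-6-hydroxy-2,4-dimethylheptan-3-one F1 (both C3 epimers of 4 are usable). F1 is silylated to the tert-butyldimethylsilyl ether F2 and converted with NaI into the iodide F3. F3 is cyclised with KOt-Bu in t-BuOH–THF, where enolisation is reversible and the hydrogen-bonded enolate oxygen is a poor nucleophile, so that only the isopropyl-side enolate can close a six-membered ring by C-alkylation. This gives 9 directly, where the route is rejoined.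

2. Step 15 (Wharton transposition). Hydrazone formation at a carbonyl flanked by two fully substituted carbons may be too slow, so that hydrazine opens the epoxide first. The fallback is a radical fragmentation. It sets out from 19, which NaBH4 reduces to the epoxy alcohol F4, and 1,1'-thiocarbonyldiimidazole converts F4 into the imidazolide F5. Bu3SnH with AIBN then generates the radical at C6', which opens the adjacent epoxide and, after hydrogen transfer, gives 21 with the C4' oxygen configuration unchanged. The route is rejoined at 21.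

3. Step 25 (Wittig reaction on the lactol). Only the small open-chain share of 15 reacts, so the basic polyenyl ylide may decompose faster than it adds, and the lactol may lose water to a furan. The fallback is a Horner–Wadsworth–Emmons olefination. It sets out from 33: the bromide 34 is made as in step 24 but heated with P(OEt)3 (Arbuzov reaction) to give the diethyl phosphonate F6. Its carbanion (NaN(SiMe3)2, THF, −78 → 0 °C) is more nucleophilic, less basic and longer-lived than the ylide, and is condensed with 15 to give 37 with E geometry at C11=C12. The route is rejoined at 37.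

**Further compounds**

F1 | step 4 | (6R)-7-chloro-6-hydroxy-2,4-dimethylheptan-3-one (C4 epimers) | ClC[C@H](O)CC(C)C(=O)C(C)C
F2 | step 4 | (6R)-6-[(tert-butyldimethylsilyl)oxy]-7-chloro-2,4-dimethylheptan-3-one | ClC[C@H](O[Si](C)(C)C(C)(C)C)CC(C)C(=O)C(C)C
F3 | step 4 | (6R)-6-[(tert-butyldimethylsilyl)oxy]-7-iodo-2,4-dimethylheptan-3-one | IC[C@H](O[Si](C)(C)C(C)(C)C)CC(C)C(=O)C(C)C
F4 | step 15 | epoxy alcohol from reduction of the ring carbonyl of 19 (other centres as in 19, carbinol epimers) | C[C@]12O[C@H]1[C@H](O[Si](C(C)C)(C(C)C)C(C)C)CC(C)(C)C2O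
F5 | step 15 | O-(imidazol-1-ylcarbonothioyl) derivative of F4 | C[C@]12O[C@H]1[C@H](O[Si](C(C)C)(C(C)C)C(C)C)CC(C)(C)C2OC(=S)n1ccnc1
F6 | step 25 | diethyl {(3R,6R)-3-[(triisopropylsilyl)oxy]-12'-apo-ε-caroten-12'-yl}phosphonate | CCOP(=O)(OCC)C/C(C)=C/C=C/C=C(C)/C=C/C=C(C)/C=C/[C@H]1C(C)=C[C@H](O[Si](C(C)C)(C(C)C)C(C)C)CC1(C)C
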